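**Plan**
- Retrosynthesis (tetralone numbering: C1 = C=O, C3 = CHOH, C5 = pyranonyl, C6 = Ph, C8 = OH): the two protecting groups come off last; the pyranone (ring C) is traced back through an acylketene and a β-keto dioxinone to a C5 aldehyde, itself from a C5 ester; ring B is then cut at C4–C3 and at C1–C8a.
- Enabling feature: on ring A the benzylic carbon C4 (on C4a) and the ring carbon C8a are 1,3-related and both can be metalated (C4–H is acidified by the ortho C5 ester, C8a is reached from a bromide), so ring A can act as a 1,3-C,C-dianion, and C1–C2–C3 of ring B is a malonyl unit.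
- Helpers: C3 is raised to the ketone level and C2 is blocked as a 1,3-dithiane, which makes the three-carbon unit symmetric (no regiochemistry) and stops the 1,3-dione from aromatizing to a naphthalenediol; both helpers are removed in steps 7 and 8.
- Forward: ring A with all substituents from methyl orsellinate (bromination, MOM ether, triflate, Suzuki coupling); ring B in one pot by [3+3] double acylation; then C3 reduction, desulfurization, ester to aldehyde, dioxinone chemistry for ring C, and final unmasking.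
- Stereochemistry: the only stereocentre, C3 (S), comes from a catalyst-controlled CBS reduction of the C3 ketone right after the key step and is carried as a silyl ether through neutral or Lewis-acidic steps.

Key step: step 6

Remark: CIP analysis of the given SMILES gives (S) at C3; N,N'-dimethoxy-N,N'-dimethylmalonamide (6) is taken as a purchasable compound.

**Route**

Step 1
Reactants: 1 methyl 2,4-dihydroxy-6-methylbenzoate (methyl orsellinate)
Product: 2 methyl 3-bromo-4,6-dihydroxy-2-methylbenzoate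
Conditions: N-bromosuccinimide (1.0 equiv), MeCN, 0 °C
Reagents that add atoms: N-bromosuccinimide, O=C1CCC(=O)N1Br
Why: Electrophilic aromatic bromination is expected para to the ester-chelated 6-OH and ortho to the free 4-OH, i.e. at the ring carbon next to the methyl group, the site at which resorcylate esters of this type are normally halogenated.

Step 2
Reactants: 2 methyl 3-bromo-4,6-dihydroxy-2-methylbenzoate
Product: 3 methyl 3-bromo-6-hydroxy-4-(methoxymethoxy)-2-methylbenzoate
Conditions: MOMCl (1.1 equiv), i-Pr2NEt, CH2Cl2, 0 °C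
Reagents that add atoms: chloromethyl methyl ether, COCCl
Why: O-Alkylation (MOM ether formation) should take the free 4-OH, because the 6-OH is held in a hydrogen bond to the ester carbonyl.

Step 3
Reactants: 3 methyl 3-bromo-6-hydroxy-4-(methoxymethoxy)-2-methylbenzoate
Product: 4 methyl 3-bromo-4-(methoxymethoxy)-2-methyl-6-(trifluoromethanesulfonyloxy)benzoate
Conditions: Tf2O, pyridine, CH2Cl2, 0 °C
Reagents that add atoms: trifluoromethanesulfonic anhydride, O=S(=O)(OS(=O)(=O)C(F)(F)F)C(F)(F)F
Why: O-Sulfonylation of the remaining phenol gives the aryl triflate that serves as the cross-coupling handle.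

Step 4
Reactants: 4 methyl 3-bromo-4-(methoxymethoxy)-2-methyl-6-(trifluoromethanesulfonyloxy)benzoate
Product: 5 methyl 4-bromo-5-(methoxymethoxy)-3-methyl-[1,1'-biphenyl]-2-carboxylate
Conditions: PhB(OH)2 (1.3 equiv), PdCl2 (3 mol %, no added ligand), KF, MeCN/H2O, rt
Reagents that add atoms: phenylboronic acid, OB(O)c1ccccc1
Why: Suzuki–Miyaura coupling under ligand-free PdCl2/KF conditions, which favour the ester-activated C–OTf bond over the electron-rich, doubly ortho-substituted C–Br bond, should install the phenyl ring and keep the bromide for step 6.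

Step 5
Reactants: 6 N,N'-dimethoxy-N,N'-dimethylmalonamide
Product: 7 N,N'-dimethoxy-N,N'-dimethyl-1,3-dithiane-2,2-dicarboxamide
Conditions: NaH (2.2 equiv), TsS(CH2)3STs, THF/DMF, 0 °C to rt
Reagents that add atoms: S,S'-propane-1,3-diyl bis(4-methylbenzenesulfonothioate), Cc1ccc(cc1)S(=O)(=O)SCCCSS(=O)(=O)c1ccc(C)cc1
Why: Double sulfenylation of the malonamide enolate by the bis-thiosulfonate (thiosulfonate-based 1,3-dithiane synthesis from an active methylene compound) closes the dithiane on the central carbon with loss of two sulfinate ions.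

Step 6
Reactants: 5 methyl 4-bromo-5-(methoxymethoxy)-3-methyl-[1,1'-biphenyl]-2-carboxylate; 7 N,N'-dimethoxy-N,N'-dimethyl-1,3-dithiane-2,2-dicarboxamide
Product: 10 methyl 8'-(methoxymethoxy)-1',3'-dioxo-6'-phenyl-3',4'-dihydro-1'H-spiro[[1,3]dithiane-2,2'-naphthalene]-5'-carboxylate, via dilithiated arene 8 (not isolated), via dilithium bis-hemiaminal adduct 9 (not isolated)
Conditions: LiN(i-Pr)2 (1.05 equiv), THF, −78 °C; t-BuLi (3.1 equiv, one of them re-deprotonates i-Pr2NH), −100 °C; 7 (1.0 equiv, slow addition), −100 to −40 °C; aq. NH4Cl, then 1 M HCl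
Reagents that add atoms: none
Why: Proposed new method: lateral deprotonation of the ortho-toluate methyl group (the anion is an ester-stabilized ortho-quinodimethane enolate, which also masks the C5 ester) followed by bromine–lithium exchange gives the 1,3-C,C-dianion 8, whose aryllithium adds to one Weinreb amide of 7 and whose benzylic carbon then attacks the second, so that ring B is closed by a 6-exo-trig nucleophilic acyl addition and both new bonds (C1–C8a and C3–C4) exist before work-up. The two N-methoxy-N-methyl tetrahedral alkoxides of 9 are chelate-stabilized, so no ketone is exposed to organolithium until acid releases dione 10. The closest known reaction types are the acylation of laterally lithiated ortho-toluates by Weinreb amides and the Parham cycloacylation of aryllithiums made by halogen–lithium exchange, merged here into one dianion–dielectrophile [3+3] annulation that has not been shown for an aryl/benzyl dianion and a malonyl unit. No stereocentre is formed; the spiro-dithiane at C2 removes both alpha-hydrogens, so 10 cannot tautomerize to a naphthalene-1,3-diol. Regioselectivity is not an issue because the two acyl carbons of 7 are equivalent, and oligomerization should be held back by slow addition of 7 and by the intramolecular second acylation.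

Step 7
Reactants: 10 methyl 8'-(methoxymethoxy)-1',3'-dioxo-6'-phenyl-3',4'-dihydro-1'H-spiro[[1,3]dithiane-2,2'-naphthalene]-5'-carboxylate
Product: 11 methyl (3'S)-3'-hydroxy-8'-(methoxymethoxy)-1'-oxo-6'-phenyl-3',4'-dihydro-1'H-spiro[[1,3]dithiane-2,2'-naphthalene]-5'-carboxylate
Conditions: (R)-1-methyl-3,3-diphenyltetrahydro-1H,3H-pyrrolo[1,2-c][1,3,2]oxazaborole ((R)-Me-CBS, C18H20BNO; 0.5 equiv), BH3·SMe2, THF, −40 to −20 °C; MeOH, then H2O
Reagents that add atoms: none
Why: Corey–Bakshi–Shibata reduction should take the non-conjugated C3 ketone in preference to the aryl ketone C1 (flanked by the peri MOM ether and the quaternary spiro carbon), and the (R)-oxazaborolidine, treating the spiro carbon C2 as the large group and the benzylic CH2 as the small one, should deliver hydride to the face that gives the (S)-carbinol.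

Step 8
Reactants: 11 methyl (3'S)-3'-hydroxy-8'-(methoxymethoxy)-1'-oxo-6'-phenyl-3',4'-dihydro-1'H-spiro[[1,3]dithiane-2,2'-naphthalene]-5'-carboxylate
Product: 12 methyl (7S)-7-hydroxy-4-(methoxymethoxy)-5-oxo-2-phenyl-5,6,7,8-tetrahydronaphthalene-1-carboxylate
Conditions: Raney Ni (W-2 grade, acetone-deactivated), EtOH, rt
Reagents that add atoms: none
Why: Raney nickel desulfurization (Mozingo-type C–S hydrogenolysis) turns the blocked C2 into CH2 under neutral conditions that should leave the β-hydroxy ketone and the C3 configuration untouched.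

Step 9
Reactants: 12 methyl (7S)-7-hydroxy-4-(methoxymethoxy)-5-oxo-2-phenyl-5,6,7,8-tetrahydronaphthalene-1-carboxylate
Product: 13 methyl (7S)-7-[(tert-butyldimethylsilyl)oxy]-4-(methoxymethoxy)-5-oxo-2-phenyl-5,6,7,8-tetrahydronaphthalene-1-carboxylate
Conditions: TBSCl, imidazole, DMF, rt
Reagents that add atoms: tert-butyldimethylsilyl chloride, CC(C)(C)[Si](C)(C)Cl
Why: Silyl ether formation under weakly basic conditions protects C3–OH against the later oxidations without provoking β-elimination.

Step 10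
Reactants: 13 methyl (7S)-7-[(tert-butyldimethylsilyl)oxy]-4-(methoxymethoxy)-5-oxo-2-phenyl-5,6,7,8-tetrahydronaphthalene-1-carboxylate
Product: 14 (3S)-3-[(tert-butyldimethylsilyl)oxy]-5-(hydroxymethyl)-8-(methoxymethoxy)-6-phenyl-1,2,3,4-tetrahydronaphthalen-1-ol (mixture of C1 epimers)
Conditions: i-Bu2AlH (6 equiv), CH2Cl2, −78 to 0 °C; aq. Rochelle salt
Reagents that add atoms: none
Why: Hydride reduction with i-Bu2AlH takes the hindered ester to the benzylic primary alcohol and, unavoidably, the ketone to the benzylic secondary alcohol (epimer mixture of no consequence), while the weakly basic aluminium alkoxides disfavour silyl migration.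

Step 11
Reactants: 14 (3S)-3-[(tert-butyldimethylsilyl)oxy]-5-(hydroxymethyl)-8-(methoxymethoxy)-6-phenyl-1,2,3,4-tetrahydronaphthalen-1-ol
Product: 15 (7S)-7-[(tert-butyldimethylsilyl)oxy]-4-(methoxymethoxy)-5-oxo-2-phenyl-5,6,7,8-tetrahydronaphthalene-1-carbaldehyde
Conditions: Dess–Martin periodinane (3 equiv), NaHCO3, CH2Cl2, rt
Reagents that add atoms: none
Why: Dess–Martin oxidation returns both benzylic alcohols to the carbonyl level, giving the aryl aldehyde and restoring the C1 ketone, which also removes the C1 epimer mixture.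

Step 12
Reactants: 16 2,2,6-trimethyl-4H-1,3-dioxin-4-one
Product: 17 trimethyl[(2,2-dimethyl-6-methylidene-6H-1,3-dioxin-4-yl)oxy]silane
Conditions: LiN(i-Pr)2, THF, −78 °C; Me3SiCl
Reagents that add atoms: chlorotrimethylsilane, C[Si](C)(C)Cl
Why: γ-Deprotonation of the dioxinone and O-silylation of the dienolate give the silyl dienol ether, a masked acetoacetate γ-nucleophile.

Step 13
Reactants: 15 (7S)-7-[(tert-butyldimethylsilyl)oxy]-4-(methoxymethoxy)-5-oxo-2-phenyl-5,6,7,8-tetrahydronaphthalene-1-carbaldehyde; 17 trimethyl[(2,2-dimethyl-6-methylidene-6H-1,3-dioxin-4-yl)oxy]silane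
Product: 18 6-{2-[(7S)-7-[(tert-butyldimethylsilyl)oxy]-4-(methoxymethoxy)-5-oxo-2-phenyl-5,6,7,8-tetrahydronaphthalen-1-yl]-2-hydroxyethyl}-2,2-dimethyl-4H-1,3-dioxin-4-one (mixture of carbinol epimers)
Conditions: BF3·OEt2 (1.5 equiv), CH2Cl2, −78 °C; aq. NaHCO3
Reagents that add atoms: none
Why: Vinylogous Mukaiyama aldol addition under BF3 activation should occur at the γ-carbon of 17 and at the aldehyde only, the hindered conjugated ketone being far less electrophilic; the new carbinol centre is oxidized in step 14, so its configuration does not matter.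

Step 14
Reactants: 18 6-{2-[(7S)-7-[(tert-butyldimethylsilyl)oxy]-4-(methoxymethoxy)-5-oxo-2-phenyl-5,6,7,8-tetrahydronaphthalen-1-yl]-2-hydroxyethyl}-2,2-dimethyl-4H-1,3-dioxin-4-one
Product: 19 6-{2-[(7S)-7-[(tert-butyldimethylsilyl)oxy]-4-(methoxymethoxy)-5-oxo-2-phenyl-5,6,7,8-tetrahydronaphthalen-1-yl]-2-oxoethyl}-2,2-dimethyl-4H-1,3-dioxin-4-one
Conditions: Dess–Martin periodinane, NaHCO3, CH2Cl2, 0 °C to rt
Reagents that add atoms: none
Why: Dess–Martin oxidation of the benzylic secondary alcohol gives the β-keto dioxinone that is the acylketene precursor.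

Step 15
Reactants: 19 6-{2-[(7S)-7-[(tert-butyldimethylsilyl)oxy]-4-(methoxymethoxy)-5-oxo-2-phenyl-5,6,7,8-tetrahydronaphthalen-1-yl]-2-oxoethyl}-2,2-dimethyl-4H-1,3-dioxin-4-one
Product: 21 (3S)-3-[(tert-butyldimethylsilyl)oxy]-5-(4-hydroxy-2-oxo-2H-pyran-6-yl)-8-(methoxymethoxy)-6-phenyl-3,4-dihydronaphthalen-1(2H)-one, via acylketene 20 (not isolated)
Conditions: toluene, 110 °C
Reagents that add atoms: none
Why: Thermal retro-[4+2] cycloreversion of the dioxinone expels acetone, and the acylketene is captured by the enol oxygen of the aryl ketone (lactonization) to give the 4-hydroxy-2-pyranone under neutral conditions.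

Step 16
Reactants: 21 (3S)-3-[(tert-butyldimethylsilyl)oxy]-5-(4-hydroxy-2-oxo-2H-pyran-6-yl)-8-(methoxymethoxy)-6-phenyl-3,4-dihydronaphthalen-1(2H)-one
Product: 22 wailupemycin F, (3S)-3,8-dihydroxy-5-(4-hydroxy-2-oxo-2H-pyran-6-yl)-6-phenyl-3,4-dihydronaphthalen-1(2H)-one
Conditions: HCl (1.25 M in MeOH), 0 °C to rt
Reagents that add atoms: none
Why: Acid-catalysed methanolysis should cleave the aryl MOM acetal and the secondary silyl ether in one operation under conditions mild enough to spare the β-hydroxy ketone, and it does not touch the C3 configuration.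

**Compound list**
1 | methyl 2,4-dihydroxy-6-methylbenzoate (methyl orsellinate) | COC(=O)c1c(C)cc(O)cc1O | starting material
2 | methyl 3-bromo-4,6-dihydroxy-2-methylbenzoate | COC(=O)c1c(C)c(Br)c(O)cc1O | intermediate
3 | methyl 3-bromo-6-hydroxy-4-(methoxymethoxy)-2-methylbenzoate | COC(=O)c1c(C)c(Br)c(OCOC)cc1O | intermediate
4 | methyl 3-bromo-4-(methoxymethoxy)-2-methyl-6-(trifluoromethanesulfonyloxy)benzoate | COC(=O)c1c(C)c(Br)c(OCOC)cc1OS(=O)(=O)C(F)(F)F | intermediate
5 | methyl 4-bromo-5-(methoxymethoxy)-3-methyl-[1,1'-biphenyl]-2-carboxylate | COC(=O)c1c(C)c(Br)c(OCOC)cc1-c1ccccc1 | intermediate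
6 | N,N'-dimethoxy-N,N'-dimethylmalonamide | CON(C)C(=O)CC(=O)N(C)OC | starting material
7 | N,N'-dimethoxy-N,N'-dimethyl-1,3-dithiane-2,2-dicarboxamide | CON(C)C(=O)C1(C(=O)N(C)OC)SCCCS1 | intermediate
8 | methyl 4-lithio-3-(lithiomethyl)-5-(methoxymethoxy)-[1,1'-biphenyl]-2-carboxylate (dilithiated arene, not isolated) | COC(=O)c1c(C[Li])c([Li])c(OCOC)cc1-c1ccccc1 | intermediate
9 | dilithium 1',3'-bis[methoxy(methyl)amino]-1',3'-diolate of the spiro[dithiane-naphthalene] ester (bis-hemiaminal adduct, not isolated) | [Li]OC1(N(C)OC)c2c(OCOC)cc(-c3ccccc3)c(C(=O)OC)c2CC(O[Li])(N(C)OC)C12SCCCS2 | intermediate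
10 | methyl 8'-(methoxymethoxy)-1',3'-dioxo-6'-phenyl-3',4'-dihydro-1'H-spiro[[1,3]dithiane-2,2'-naphthalene]-5'-carboxylate | O=C1c2c(OCOC)cc(-c3ccccc3)c(C(=O)OC)c2CC(=O)C12SCCCS2 | intermediate
11 | methyl (3'S)-3'-hydroxy-8'-(methoxymethoxy)-1'-oxo-6'-phenyl-3',4'-dihydro-1'H-spiro[[1,3]dithiane-2,2'-naphthalene]-5'-carboxylate | O=C1c2c(OCOC)cc(-c3ccccc3)c(C(=O)OC)c2C[C@H](O)C12SCCCS2 | intermediate
12 | methyl (7S)-7-hydroxy-4-(methoxymethoxy)-5-oxo-2-phenyl-5,6,7,8-tetrahydronaphthalene-1-carboxylate | O=C1C[C@@H](O)Cc2c1c(OCOC)cc(-c1ccccc1)c2C(=O)OC | intermediate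
13 | methyl (7S)-7-[(tert-butyldimethylsilyl)oxy]-4-(methoxymethoxy)-5-oxo-2-phenyl-5,6,7,8-tetrahydronaphthalene-1-carboxylate | O=C1C[C@@H](O[Si](C)(C)C(C)(C)C)Cc2c1c(OCOC)cc(-c1ccccc1)c2C(=O)OC | intermediate
14 | (3S)-3-[(tert-butyldimethylsilyl)oxy]-5-(hydroxymethyl)-8-(methoxymethoxy)-6-phenyl-1,2,3,4-tetrahydronaphthalen-1-ol (C1 epimers) | OC1C[C@@H](O[Si](C)(C)C(C)(C)C)Cc2c1c(OCOC)cc(-c1ccccc1)c2CO | intermediate
15 | (7S)-7-[(tert-butyldimethylsilyl)oxy]-4-(methoxymethoxy)-5-oxo-2-phenyl-5,6,7,8-tetrahydronaphthalene-1-carbaldehyde | O=C1C[C@@H](O[Si](C)(C)C(C)(C)C)Cc2c1c(OCOC)cc(-c1ccccc1)c2C=O | intermediate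
16 | 2,2,6-trimethyl-4H-1,3-dioxin-4-one | CC1=CC(=O)OC(C)(C)O1 | starting material
17 | trimethyl[(2,2-dimethyl-6-methylidene-6H-1,3-dioxin-4-yl)oxy]silane | C=C1C=C(O[Si](C)(C)C)OC(C)(C)O1 | intermediate
18 | 6-{2-[(7S)-7-[(tert-butyldimethylsilyl)oxy]-4-(methoxymethoxy)-5-oxo-2-phenyl-5,6,7,8-tetrahydronaphthalen-1-yl]-2-hydroxyethyl}-2,2-dimethyl-4H-1,3-dioxin-4-one (carbinol epimers) | O=C1C[C@@H](O[Si](C)(C)C(C)(C)C)Cc2c1c(OCOC)cc(-c1ccccc1)c2C(O)CC1=CC(=O)OC(C)(C)O1 | intermediate
19 | 6-{2-[(7S)-7-[(tert-butyldimethylsilyl)oxy]-4-(methoxymethoxy)-5-oxo-2-phenyl-5,6,7,8-tetrahydronaphthalen-1-yl]-2-oxoethyl}-2,2-dimethyl-4H-1,3-dioxin-4-one | O=C1C[C@@H](O[Si](C)(C)C(C)(C)C)Cc2c1c(OCOC)cc(-c1ccccc1)c2C(=O)CC1=CC(=O)OC(C)(C)O1 | intermediate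
20 | 5-[(7S)-7-[(tert-butyldimethylsilyl)oxy]-4-(methoxymethoxy)-5-oxo-2-phenyl-5,6,7,8-tetrahydronaphthalen-1-yl]-3,5-dioxopent-1-en-1-one (acylketene, not isolated) | O=C1C[C@@H](O[Si](C)(C)C(C)(C)C)Cc2c1c(OCOC)cc(-c1ccccc1)c2C(=O)CC(=O)C=C=O | intermediate
21 | (3S)-3-[(tert-butyldimethylsilyl)oxy]-5-(4-hydroxy-2-oxo-2H-pyran-6-yl)-8-(methoxymethoxy)-6-phenyl-3,4-dihydronaphthalen-1(2H)-one | O=C1C[C@@H](O[Si](C)(C)C(C)(C)C)Cc2c1c(OCOC)cc(-c1ccccc1)c2-c1cc(O)cc(=O)o1 | intermediate
22 | wailupemycin F, (3S)-3,8-dihydroxy-5-(4-hydroxy-2-oxo-2H-pyran-6-yl)-6-phenyl-3,4-dihydronaphthalen-1(2H)-one | O=C1C[C@@H](O)Cc2c1c(O)cc(-c1ccccc1)c2-c1cc(O)cc(=O)o1 | target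

**Step count and risks**
Total steps: 16. Longest linear sequence: 14 (steps 1–4, 6–11, 13–16).

Steps most likely to fail:

1. Step 6 (Proposed new method). What may go wrong: the aryllithium site of the dianion may be quenched by proton transfer, the Weinreb amide may fragment under the regenerated amide base, or intermolecular double addition may outrun the ring-closing acylation and give oligomers. The fallback uses known chemistry, sets out from 5 and returns at 10. Bromine–lithium exchange alone (t-BuLi, THF, −100 °C) and acylation with excess 7 would give the aryl ketone methyl 5-(methoxymethoxy)-4-{2-[methoxy(methyl)carbamoyl]-1,3-dithiane-2-carbonyl}-3-methyl-[1,1'-biphenyl]-2-carboxylate F1. Lateral lithiation of its methyl group with LiN(i-Pr)2 (now flanked by ester and ketone) and 6-exo-trig acylation by the remaining Weinreb amide would then close ring B to 10.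

2. Step 7. What may go wrong: incomplete discrimination between the two ketones (over-reduction at C1) or loss of facial selectivity through borane coordination to the dithiane sulfurs. The fallback sets the stereocentre before ring closure; it sets out from 5 and returns at 11. Lateral lithiation of 5 (LiN(i-Pr)2, 2 equiv) and mono-acylation with excess 7 would give the open-chain benzyl ketone methyl 4-bromo-3-(2-{2-[methoxy(methyl)carbamoyl]-1,3-dithian-2-yl}-2-oxoethyl)-5-(methoxymethoxy)-[1,1'-biphenyl]-2-carboxylate F2, which has a single ketone. CBS reduction with the same (R)-oxazaborolidine would give methyl 4-bromo-3-[(2S)-2-hydroxy-2-{2-[methoxy(methyl)carbamoyl]-1,3-dithian-2-yl}ethyl]-5-(methoxymethoxy)-[1,1'-biphenyl]-2-carboxylate F3. Treatment with t-BuLi (3 equiv, −100 °C; alkoxide formation, then exchange) would close ring B by Parham cycloacylation onto the Weinreb amide to give 11.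

3. Step 16. What may go wrong: acid-promoted β-elimination of the C3 oxygen followed by aromatization of ring B to the naphthol. The fallback replaces the one-pot protic unmasking by two orthogonal, non-hydrolytic operations; it sets out from 21 and returns at 22. Me3SiBr (CH2Cl2, −30 °C) would cleave only the aryl MOM acetal to give (3S)-3-[(tert-butyldimethylsilyl)oxy]-8-hydroxy-5-(4-hydroxy-2-oxo-2H-pyran-6-yl)-6-phenyl-3,4-dihydronaphthalen-1(2H)-one F4. Pyridine-buffered HF·pyridine (THF, 0 °C) would then remove the silyl ether to give 22.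

**Further compounds**
F1 | step 6 | methyl 5-(methoxymethoxy)-4-{2-[methoxy(methyl)carbamoyl]-1,3-dithiane-2-carbonyl}-3-methyl-[1,1'-biphenyl]-2-carboxylate | COC(=O)c1c(C)c(C(=O)C2(C(=O)N(C)OC)SCCCS2)c(OCOC)cc1-c1ccccc1
F2 | step 7 | methyl 4-bromo-3-(2-{2-[methoxy(methyl)carbamoyl]-1,3-dithian-2-yl}-2-oxoethyl)-5-(methoxymethoxy)-[1,1'-biphenyl]-2-carboxylate | COC(=O)c1c(CC(=O)C2(C(=O)N(C)OC)SCCCS2)c(Br)c(OCOC)cc1-c1ccccc1
F3 | step 7 | methyl 4-bromo-3-[(2S)-2-hydroxy-2-{2-[methoxy(methyl)carbamoyl]-1,3-dithian-2-yl}ethyl]-5-(methoxymethoxy)-[1,1'-biphenyl]-2-carboxylate | COC(=O)c1c(C[C@H](O)C2(C(=O)N(C)OC)SCCCS2)c(Br)c(OCOC)cc1-c1ccccc1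
F4 | step 16 | (3S)-3-[(tert-butyldimethylsilyl)oxy]-8-hydroxy-5-(4-hydroxy-2-oxo-2H-pyran-6-yl)-6-phenyl-3,4-dihydronaphthalen-1(2H)-one | O=C1C[C@@H](O[Si](C)(C)C(C)(C)C)Cc2c1c(O)cc(-c1ccccc1)c2-c1cc(O)cc(=O)o1
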